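**Strategy.** Everything rests on cutting upper ring C at C3–C4 and O1–C2. Upper C4 is bonded to C4a of ring A, which has O1 (on C8a) ortho and the 7-oxygen para to it, so a hydroxyl group on C4 leaves readily to give an ortho-quinone methide; the epigallocatechin unit is joined to that carbon through its C8 beforehand. The precursor is thus a diaryl carbinol with one free phenol and every other hydroxyl group benzylated. A chiral phosphoric acid combines it with a gallate-derived N-(1-arylvinyl)acetamide in one operation, which forms both bonds, closes ring C as a 4H-chromene and sets C4. Hydroboration relays C4 to C3 and C2; hydrogenolysis frees the target.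

Key step: step 8

Remark 1: the target is read as robinetinidol-(4α→8)-epigallocatechin, upper unit (2R,3S,4S) with a 2,3-trans-3,4-trans ring C, lower unit (2R,3R).
Remark 2: aldehyde 5 and acid 9 are assumed to be purchasable as the benzyl ethers.
Remark 3: the sense of induction at a methide carbon that bears a di-ortho-oxygenated aryl group cannot be assigned in advance with confidence. The (R) acid is written in step 8; its (S) antipode takes its place unchanged if a test run shows the (4R) epimer to prevail. The two C4 epimers are diastereomers and can be told apart directly.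

**Route**

Step 1
Reactants: 1 (−)-epigallocatechin
Product: 2 5,7,3',4',5'-penta-O-benzyl-(−)-epigallocatechin, (2R,3R)-5,7-bis(benzyloxy)-2-[3,4,5-tris(benzyloxy)phenyl]chroman-3-ol
Conditions: BnBr (5.5 equiv), K2CO3, DMF, argon, 0 °C to rt
Reagents that add atoms: benzyl bromide, BrCc1ccccc1
Why: Williamson ether synthesis in which K2CO3 ionises only the five phenols, so that the C3 alcohol stays free and C2 and C3, which take no part, keep their configuration.

Step 2
Reactants: 2 5,7,3',4',5'-penta-O-benzyl-(−)-epigallocatechin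
Product: 3 8-bromo-5,7,3',4',5'-penta-O-benzyl-(−)-epigallocatechin
Conditions: NBS (1.0 equiv), CH2Cl2, −78 to −20 °C
Reagents that add atoms: N-bromosuccinimide, O=C1CCC(=O)N1Br
Why: Electrophilic aromatic bromination: ring A carries three oxygen substituents and is far more reactive than the 3,4,5-tribenzyloxyphenyl ring B, and in 5,7-di-O-benzyl flavan-3-ols the first bromine is known to enter at C8 in preference to C6.

Step 3
Reactants: 3 8-bromo-5,7,3',4',5'-penta-O-benzyl-(−)-epigallocatechin
Product: 4 8-bromo-3,5,7,3',4',5'-hexa-O-benzyl-(−)-epigallocatechin, (2R,3R)-3,5,7-tris(benzyloxy)-8-bromo-2-[3,4,5-tris(benzyloxy)phenyl]chroman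
Conditions: NaH, BnBr, DMF, 0 °C to rt
Reagents that add atoms: benzyl bromide, BrCc1ccccc1
Why: Williamson ether synthesis on the sodium alkoxide of the C3 alcohol, in which the aryl bromide is inert and, with no phenol left free, ring C cannot open at C2.

Step 4
Reactants: 4 8-bromo-3,5,7,3',4',5'-hexa-O-benzyl-(−)-epigallocatechin; 5 4-(benzyloxy)-2-hydroxybenzaldehyde
Product: 8 [4-(benzyloxy)-2-hydroxyphenyl](3,5,7,3',4',5'-hexa-O-benzyl-epigallocatechin-8-yl)methanol (both carbinol epimers), via 8-lithio hexa-O-benzyl-epigallocatechin 6 (not isolated), via sodium 5-(benzyloxy)-2-formylphenolate 7 (not isolated)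
Conditions: 5 (1.5 equiv), NaH, THF, 0 °C (gives 7); 4, t-BuLi (2.1 equiv), THF, −78 °C (gives 6); 7 added to 6, −78 to −20 °C; aq. NH4Cl; chromatography on Et3N-washed silica
Reagents that add atoms: none
Why: Bromine–lithium exchange followed by 1,2-addition of the aryllithium to an aldehyde whose acidic phenol has been turned into the phenoxide beforehand, so that no aryllithium is lost to proton transfer; the carbinol centre forms as a mixture of epimers, which does not matter because this carbon becomes planar in step 8.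

Step 5
Reactants: 9 3,4,5-tris(benzyloxy)benzoic acid
Product: 10 1-[3,4,5-tris(benzyloxy)phenyl]ethanone
Conditions: MeLi (2.3 equiv), THF, −78 to 0 °C; poured into cold 1 M HCl
Reagents that add atoms: methyllithium, [Li]C
Why: Ketone synthesis from a carboxylic acid and an organolithium: the lithium carboxylate takes up one MeLi to give a dilithium gem-diolate that cannot collapse to the ketone before the acidic quench, so over-addition is avoided.

Step 6
Reactants: 10 1-[3,4,5-tris(benzyloxy)phenyl]ethanone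
Product: 11 (E)-1-[3,4,5-tris(benzyloxy)phenyl]ethanone oxime
Conditions: NH2OH·HCl, NaOAc, EtOH/THF, 65 °C
Reagents that add atoms: hydroxylamine hydrochloride, NO.Cl
Why: Oxime condensation of an aryl methyl ketone, expected to give the E isomer with the hydroxyl group turned away from the aryl ring, a geometry that is of no consequence for step 7.

Step 7
Reactants: 11 (E)-1-[3,4,5-tris(benzyloxy)phenyl]ethanone oxime
Product: 13 N-{1-[3,4,5-tris(benzyloxy)phenyl]ethenyl}acetamide, via oxime O-acetate 12 (not isolated)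
Conditions: Ac2O (2 equiv), toluene, rt; then Et3P (1.2 equiv), reflux
Reagents that add atoms: acetic anhydride, CC(=O)OC(C)=O
Why: Phosphine-mediated reductive acylation of a ketoxime, in which the phosphine cleaves the N–O bond of the oxime acetate, the nitrogen ends up acetylated and the N-acetyl imine tautomerises to the enamide, while the benzyl ethers are untouched.

Step 8
Reactants: 8 [4-(benzyloxy)-2-hydroxyphenyl](hexa-O-benzyl-epigallocatechin-8-yl)methanol; 13 N-{1-[3,4,5-tris(benzyloxy)phenyl]ethenyl}acetamide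
Product: 16 (4S)-7-(benzyloxy)-2-[3,4,5-tris(benzyloxy)phenyl]-4-(3,5,7,3',4',5'-hexa-O-benzyl-epigallocatechin-8-yl)-4H-chromene, via ortho-quinone methide 14 (not isolated), via 2-acetamidochromane 15 (not isolated)
Conditions: 13 (1.5 equiv), (R)-3,3'-bis(2,4,6-triisopropylphenyl)-1,1'-binaphthyl-2,2'-diyl hydrogen phosphate (10 mol %), 4 Å molecular sieves, CHCl3, argon, 0 °C to rt, then 40 °C
Reagents that add atoms: none
Why: The phosphoric acid ionises the doubly benzylic carbinol of 8 (the water goes to the sieves) to ortho-quinone methide 14, whose methide carbon is the future upper C4 and already carries lower C8; the acid then holds the quinone methide oxygen by its P–OH and the enamide N–H by its P=O, the enamide CH2 adds to the methide carbon (C3–C4 bond), the regenerated phenol adds to the N-acyliminium carbon (O1–C2 bond) to give aminal 15, and acid-promoted loss of acetamide leaves the C2=C3 enol ether. The closest known reaction type is the chiral phosphoric acid catalysed formal [4+2] annulation of enamides or 1,3-dicarbonyl compounds with ortho-quinone methides generated from ortho-hydroxybenzhydrols, which gives 4-aryl-4H-chromenes. Ring C is closed stepwise in a formal [4+2] manner, the O1–C2 closure being a 6-exo-trig attack of the phenol oxygen on the iminium carbon. The only new stereocentre, upper C4 (S), is set by the face of the planar methide carbon that the chiral phosphate leaves open in the hydrogen-bonded assembly; the lower-unit stereocentres are remote, but they make the two C4 epimers diastereomers, so a minor epimer can be removed by chromatography. The step needs carbon and not nitrogen attack of the enamide, attack by the enamide and not by C6 of a second molecule, and ring closure through the right oxygen: the enamide is the strongest carbon nucleophile present and is used in excess, C6 is flanked by two benzyloxy groups, and the phenol ortho to the carbinol is the only free hydroxyl group in 8. Both carbinol epimers of 8 converge on the same planar intermediate, and the 7-benzyloxy group (para to C4a) together with the trioxygenated lower aryl ring should stabilise 14 enough for ionisation at or below room temperature.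

Step 9
Reactants: 16 (4S)-7-(benzyloxy)-2-[3,4,5-tris(benzyloxy)phenyl]-4-(hexa-O-benzyl-epigallocatechin-8-yl)-4H-chromene
Product: 18 deca-O-benzyl robinetinidol-(4α→8)-epigallocatechin, (2R,3S,4S)-7-(benzyloxy)-2-[3,4,5-tris(benzyloxy)phenyl]-4-(hexa-O-benzyl-epigallocatechin-8-yl)chroman-3-ol, via C3 alkylborane 17 (not isolated)
Conditions: BH3·THF (excess), THF, 0 °C to rt; then 3 M NaOH, 30% H2O2, 0 °C to rt
Reagents that add atoms: hydrogen peroxide, OO
Why: Hydroboration–oxidation of a cyclic enol ether, in which boron goes to C3 (β to O1 and away from the 2-aryl group), B and H add syn from the face opposite the bulky C4 aryl group, and oxidation with retention should give 3-OH trans to the C4 aryl group and H-2 cis to 3-OH, that is the 2,3-trans-3,4-trans triad with C2 (R) and C3 (S).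

Step 10
Reactants: 18 deca-O-benzyl robinetinidol-(4α→8)-epigallocatechin
Product: 19 robinetinidol-(4α→8)-epigallocatechin
Conditions: H2 (1 atm), Pd(OH)2 on carbon, THF/MeOH/H2O, rt; filtration under argon, lyophilisation
Reagents that add atoms: none
Why: Hydrogenolysis of the ten benzyl ethers (nine aryl, one alkyl) over Pd(OH)2 on carbon, a standard last step for benzylated proanthocyanidins, which leaves the interflavan C–C bond, the ring C ethers and all five stereocentres untouched.

**Compound list**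

1 | (−)-epigallocatechin, (2R,3R) | Oc1cc(O)c2c(c1)O[C@H](c1cc(O)c(O)c(O)c1)[C@H](O)C2 | starting material
2 | 5,7,3',4',5'-penta-O-benzyl-(−)-epigallocatechin | c9ccccc9COc1cc(OCc9ccccc9)c2c(c1)O[C@H](c1cc(OCc9ccccc9)c(OCc9ccccc9)c(OCc9ccccc9)c1)[C@H](O)C2 | intermediate
3 | 8-bromo-5,7,3',4',5'-penta-O-benzyl-(−)-epigallocatechin | Brc1c(OCc9ccccc9)cc(OCc9ccccc9)c2c1O[C@H](c1cc(OCc9ccccc9)c(OCc9ccccc9)c(OCc9ccccc9)c1)[C@H](O)C2 | intermediate
4 | 8-bromo-3,5,7,3',4',5'-hexa-O-benzyl-(−)-epigallocatechin | Brc1c(OCc9ccccc9)cc(OCc9ccccc9)c2c1O[C@H](c1cc(OCc9ccccc9)c(OCc9ccccc9)c(OCc9ccccc9)c1)[C@H](OCc9ccccc9)C2 | intermediate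
5 | 4-(benzyloxy)-2-hydroxybenzaldehyde | O=Cc1ccc(OCc9ccccc9)cc1O | starting material
6 | 8-lithio-3,5,7,3',4',5'-hexa-O-benzyl-epigallocatechin (formed in the flask) | [Li]c1c(OCc9ccccc9)cc(OCc9ccccc9)c2c1O[C@H](c1cc(OCc9ccccc9)c(OCc9ccccc9)c(OCc9ccccc9)c1)[C@H](OCc9ccccc9)C2 | intermediate
7 | sodium 5-(benzyloxy)-2-formylphenolate (formed in the flask) | [Na+].[O-]c1cc(OCc9ccccc9)ccc1C=O | intermediate
8 | [4-(benzyloxy)-2-hydroxyphenyl]{(2R,3R)-3,5,7-tris(benzyloxy)-2-[3,4,5-tris(benzyloxy)phenyl]chroman-8-yl}methanol, both carbinol epimers | OC(c1ccc(OCc9ccccc9)cc1O)c1c(OCc9ccccc9)cc(OCc9ccccc9)c2c1O[C@H](c1cc(OCc9ccccc9)c(OCc9ccccc9)c(OCc9ccccc9)c1)[C@H](OCc9ccccc9)C2 | intermediate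
9 | 3,4,5-tris(benzyloxy)benzoic acid | OC(=O)c1cc(OCc9ccccc9)c(OCc9ccccc9)c(OCc9ccccc9)c1 | starting material
10 | 1-[3,4,5-tris(benzyloxy)phenyl]ethanone | CC(=O)c1cc(OCc9ccccc9)c(OCc9ccccc9)c(OCc9ccccc9)c1 | intermediate
11 | (E)-1-[3,4,5-tris(benzyloxy)phenyl]ethanone oxime | C/C(=N\O)c1cc(OCc9ccccc9)c(OCc9ccccc9)c(OCc9ccccc9)c1 | intermediate
12 | (E)-1-[3,4,5-tris(benzyloxy)phenyl]ethanone O-acetyloxime (formed in the flask) | C/C(=N\OC(C)=O)c1cc(OCc9ccccc9)c(OCc9ccccc9)c(OCc9ccccc9)c1 | intermediate
13 | N-{1-[3,4,5-tris(benzyloxy)phenyl]ethenyl}acetamide | CC(=O)NC(=C)c1cc(OCc9ccccc9)c(OCc9ccccc9)c(OCc9ccccc9)c1 | intermediate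
14 | ortho-quinone methide: 3-(benzyloxy)-6-[(hexa-O-benzyl-epigallocatechin-8-yl)methylidene]cyclohexa-2,4-dien-1-one (formed in the flask, alkene geometry open) | O=C1C=C(OCc9ccccc9)C=CC1=Cc1c(OCc9ccccc9)cc(OCc9ccccc9)c2c1O[C@H](c1cc(OCc9ccccc9)c(OCc9ccccc9)c(OCc9ccccc9)c1)[C@H](OCc9ccccc9)C2 | intermediate
15 | (4S)-2-acetamido-7-(benzyloxy)-2-[3,4,5-tris(benzyloxy)phenyl]-4-(hexa-O-benzyl-epigallocatechin-8-yl)chromane, C2 epimers (formed in the flask) | c9ccccc9COc1ccc2c(c1)OC(NC(C)=O)(c1cc(OCc9ccccc9)c(OCc9ccccc9)c(OCc9ccccc9)c1)C[C@@H]2c1c(OCc9ccccc9)cc(OCc9ccccc9)c3c1O[C@H](c1cc(OCc9ccccc9)c(OCc9ccccc9)c(OCc9ccccc9)c1)[C@H](OCc9ccccc9)C3 | intermediate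
16 | (4S)-7-(benzyloxy)-2-[3,4,5-tris(benzyloxy)phenyl]-4-{(2R,3R)-3,5,7-tris(benzyloxy)-2-[3,4,5-tris(benzyloxy)phenyl]chroman-8-yl}-4H-chromene | c9ccccc9COc1ccc2c(c1)OC(c1cc(OCc9ccccc9)c(OCc9ccccc9)c(OCc9ccccc9)c1)=C[C@@H]2c1c(OCc9ccccc9)cc(OCc9ccccc9)c3c1O[C@H](c1cc(OCc9ccccc9)c(OCc9ccccc9)c(OCc9ccccc9)c1)[C@H](OCc9ccccc9)C3 | intermediate
17 | C3 alkylborane (3-BH2) from syn addition of borane to 16 anti to the C4 aryl group (formed in the flask) | c9ccccc9COc1ccc2c(c1)O[C@H](c1cc(OCc9ccccc9)c(OCc9ccccc9)c(OCc9ccccc9)c1)[C@@H](B)[C@@H]2c1c(OCc9ccccc9)cc(OCc9ccccc9)c3c1O[C@H](c1cc(OCc9ccccc9)c(OCc9ccccc9)c(OCc9ccccc9)c1)[C@H](OCc9ccccc9)C3 | intermediate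
18 | (2R,3S,4S)-7-(benzyloxy)-2-[3,4,5-tris(benzyloxy)phenyl]-4-{(2R,3R)-3,5,7-tris(benzyloxy)-2-[3,4,5-tris(benzyloxy)phenyl]chroman-8-yl}chroman-3-ol | c9ccccc9COc1ccc2c(c1)O[C@H](c1cc(OCc9ccccc9)c(OCc9ccccc9)c(OCc9ccccc9)c1)[C@@H](O)[C@@H]2c1c(OCc9ccccc9)cc(OCc9ccccc9)c3c1O[C@H](c1cc(OCc9ccccc9)c(OCc9ccccc9)c(OCc9ccccc9)c1)[C@H](OCc9ccccc9)C3 | intermediate
19 | robinetinidol-(4α→8)-epigallocatechin, (2R,3S,4S)-2-(3,4,5-trihydroxyphenyl)-4-[(2R,3R)-3,5,7-trihydroxy-2-(3,4,5-trihydroxyphenyl)chroman-8-yl]chroman-3,7-diol | Oc1ccc2c(c1)O[C@H](c1cc(O)c(O)c(O)c1)[C@@H](O)[C@@H]2c1c(O)cc(O)c2c1O[C@H](c1cc(O)c(O)c(O)c1)[C@H](O)C2 | target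

**Count and risks**

Total step count: 10. Longest linear sequence: 7 steps (steps 1, 2, 3, 4, 8, 9, 10).

Steps most likely to fail:

1. Step 8. The process at risk is facial discrimination at the methide carbon, whose di-ortho-oxygenated aryl group is twisted out of plane and whose lower unit may be mismatched with the catalyst; a second risk is consumption of 14 by arylation at C6 of another molecule. Fallback, setting out from 8 and 10 and coming back at 16: catalyst control is given up and replaced by separation of diastereomers. Ketone 10 is silylated (t-BuMe2SiOTf, Et3N, CH2Cl2) to tert-butyl(dimethyl){1-[3,4,5-tris(benzyloxy)phenyl]ethenyloxy}silane F1, which is used in large excess with 8, catalytic diphenyl phosphate and 4 Å molecular sieves in CH2Cl2. Inverse-electron-demand hetero-Diels–Alder reaction of 14 (Mukaiyama–Michael addition, then ring closure by the phenol) should give the 2-(tert-butyldimethylsilyloxy)chromane F2. Warming F2 with pyridinium p-toluenesulfonate in toluene eliminates the silanol and gives 16 together with its (4R) epimer F3; since these are diastereomers, they are separated by chromatography.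

2. Step 4. The process at risk is slow addition of the hindered aryllithium to the electron-rich, poorly soluble phenoxide aldehyde, so that 6 is protonated or rearranges by metalation of an ortho benzyl ether before it adds. Fallback, setting out from 4 and 5 and coming back at 8: the phenol of 5 is capped (allyl bromide, K2CO3, DMF) as 2-(allyloxy)-4-(benzyloxy)benzaldehyde F4, an aldehyde of normal electrophilicity. F4 takes up 6 at −78 °C to give [2-(allyloxy)-4-(benzyloxy)phenyl](hexa-O-benzyl-epigallocatechin-8-yl)methanol F5. The allyl group is then removed with catalytic Pd(PPh3)4 (zerovalent palladium) and morpholine in THF at rt, neutral conditions that leave the benzyl ethers and the acid-labile carbinol alone, to give 8.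

3. Step 9. The process at risk is sluggish or face-unselective hydroboration of the hindered trisubstituted enol ether, or β-elimination of the C3 borane with opening of ring C. Fallback, setting out from 16 and coming back at 18: epoxidation with dimethyldioxirane in acetone/CH2Cl2/MeOH at −20 °C, from the face opposite the C4 aryl group, gives the 2,3-epoxide of 16 F6. Methanol opens F6 in the flask at the acetal carbon C2 to the 2-methoxyflavan-3-ol F7. Ionic reduction (Et3SiH, BF3·OEt2, CH2Cl2, −40 °C) then delivers hydride axially to the C2 oxocarbenium ion, which places the 2-aryl group equatorial and trans to 3-OH, as in the reduction of aryl ketals to β-C-aryl glycosides, and gives 18.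

**Further compounds**

F1 | step 8 | tert-butyl(dimethyl){1-[3,4,5-tris(benzyloxy)phenyl]ethenyloxy}silane | C=C(O[Si](C)(C)C(C)(C)C)c1cc(OCc9ccccc9)c(OCc9ccccc9)c(OCc9ccccc9)c1
F2 | step 8 | 7-(benzyloxy)-2-(tert-butyldimethylsilyloxy)-2-[3,4,5-tris(benzyloxy)phenyl]-4-(hexa-O-benzyl-epigallocatechin-8-yl)chromane, mixture at C2 and C4 | c9ccccc9COc1ccc2c(c1)OC(O[Si](C)(C)C(C)(C)C)(c1cc(OCc9ccccc9)c(OCc9ccccc9)c(OCc9ccccc9)c1)CC2c1c(OCc9ccccc9)cc(OCc9ccccc9)c3c1O[C@H](c1cc(OCc9ccccc9)c(OCc9ccccc9)c(OCc9ccccc9)c1)[C@H](OCc9ccccc9)C3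
F3 | step 8 | (4R) epimer of 16 | c9ccccc9COc1ccc2c(c1)OC(c1cc(OCc9ccccc9)c(OCc9ccccc9)c(OCc9ccccc9)c1)=C[C@H]2c1c(OCc9ccccc9)cc(OCc9ccccc9)c3c1O[C@H](c1cc(OCc9ccccc9)c(OCc9ccccc9)c(OCc9ccccc9)c1)[C@H](OCc9ccccc9)C3
F4 | step 4 | 2-(allyloxy)-4-(benzyloxy)benzaldehyde | O=Cc1ccc(OCc9ccccc9)cc1OCC=C
F5 | step 4 | [2-(allyloxy)-4-(benzyloxy)phenyl](hexa-O-benzyl-epigallocatechin-8-yl)methanol, both carbinol epimers | OC(c1ccc(OCc9ccccc9)cc1OCC=C)c1c(OCc9ccccc9)cc(OCc9ccccc9)c2c1O[C@H](c1cc(OCc9ccccc9)c(OCc9ccccc9)c(OCc9ccccc9)c1)[C@H](OCc9ccccc9)C2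
F6 | step 9 | 2,3-epoxide of 16, oxygen anti to the C4 aryl group | c9ccccc9COc1ccc2c(c1)O[C@]4(c1cc(OCc9ccccc9)c(OCc9ccccc9)c(OCc9ccccc9)c1)[C@@H](O4)[C@@H]2c1c(OCc9ccccc9)cc(OCc9ccccc9)c3c1O[C@H](c1cc(OCc9ccccc9)c(OCc9ccccc9)c(OCc9ccccc9)c1)[C@H](OCc9ccccc9)C3
F7 | step 9 | (3S,4S)-7-(benzyloxy)-2-methoxy-2-[3,4,5-tris(benzyloxy)phenyl]-4-(hexa-O-benzyl-epigallocatechin-8-yl)chroman-3-ol, C2 anomers | c9ccccc9COc1ccc2c(c1)OC(OC)(c1cc(OCc9ccccc9)c(OCc9ccccc9)c(OCc9ccccc9)c1)[C@@H](O)[C@@H]2c1c(OCc9ccccc9)cc(OCc9ccccc9)c3c1O[C@H](c1cc(OCc9ccccc9)c(OCc9ccccc9)c(OCc9ccccc9)c1)[C@H](OCc9ccccc9)C3
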